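## Retrosynthetic overview

1. The acetate is installed last (free ω-alcohol ← TBDPS ether). The exocyclic methylene comes from the lactone α-CH2 by carboxylation and decarboxylative Mannich methylenation.
2. The trans 4-carboxy-γ-lactone core goes back to a lactone imide and then to a syn-aldol adduct. The key C–C bond (C2–C3 of the oxolane) is made by an intermolecular Evans boron aldol between an N-succinyl (S)-4-benzyloxazolidinone (methyl half-ester) and 14-silyloxytetradecanal, which sets both stereocentres.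
3. Aldehyde fragment: tetradecane-1,14-diol, mono-silylation, oxidation. Imide fragment: (S)-4-benzyloxazolidin-2-one plus methyl 4-chloro-4-oxobutanoate.
4. Ring order: the target has one ring, the γ-lactone. It is closed by lactonization of the aldol adduct directly after the C–C bond formation; the oxazolidinone is only an auxiliary.

Assumption: the target SMILES is read as the trans (2R,3S) acid (oxolane numbering, C2 carries the side chain, C3 the CO2H); compounds 1, 4 and 5 are bought.

## Route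

Step 1
Reactants: 1 tetradecane-1,14-diol
Product: 2 14-[(tert-butyldiphenylsilyl)oxy]tetradecan-1-ol
Conditions: 1 (3 equiv), TBDPSCl (1 equiv), imidazole (1.2 equiv), DMF/THF, 0 °C → rt; excess 1 recovered
Reagents that add atoms: tert-butyl(chloro)diphenylsilane (TBDPSCl), CC(C)(C)[Si](Cl)(c1ccccc1)c1ccccc1
Why: Silyl ether formation on a primary alcohol; the two ends of 1 are equivalent and the threefold excess of diol makes the mono-ether the main product.

Step 2
Reactants: 2 14-[(tert-butyldiphenylsilyl)oxy]tetradecan-1-ol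
Product: 3 14-[(tert-butyldiphenylsilyl)oxy]tetradecanal
Conditions: 2,2,6,6-tetramethylpiperidin-1-oxyl (10 mol %), PhI(OAc)2 (1.1 equiv), CH2Cl2, rt
Reagents that add atoms: none
Why: Nitroxyl-catalysed (oxoammonium) oxidation of a primary alcohol stops at the aldehyde and leaves the silyl ether untouched.

Step 3
Reactants: 4 (4S)-4-benzyl-1,3-oxazolidin-2-one; 5 methyl 4-chloro-4-oxobutanoate
Product: 7 methyl 4-[(4S)-4-benzyl-2-oxo-1,3-oxazolidin-3-yl]-4-oxobutanoate, via N-lithio oxazolidinone 6 (not isolated)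
Conditions: n-BuLi (1.05 equiv), THF, −78 °C; then 5, −78 → 0 °C
Reagents that add atoms: none
Why: N-acylation of the lithiated oxazolidinone; the acid chloride is far more electrophilic than the methyl ester, so only the imide forms.

Step 4
Reactants: 7 methyl 4-[(4S)-4-benzyl-2-oxo-1,3-oxazolidin-3-yl]-4-oxobutanoate; 3 14-[(tert-butyldiphenylsilyl)oxy]tetradecanal
Product: 11 (4S)-4-benzyl-3-[(2R,3S)-2-{13-[(tert-butyldiphenylsilyl)oxy]tridecyl}-5-oxooxolane-3-carbonyl]-1,3-oxazolidin-2-one, via Z-boron enolate 8 (not isolated), via boron aldolate 9 (not isolated), via syn-aldol hydroxy ester 10 (not isolated)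
Conditions: 7, Bu2BOTf (1.1 equiv), iPr2NEt (1.2 equiv), CH2Cl2, 0 °C; 3 (1.1 equiv), −78 → 0 °C; pH 7 buffer, MeOH, 30% H2O2, 0 °C; crude with TsOH·H2O (10 mol %), CH2Cl2, rt
Reagents that add atoms: none
Why: Evans syn aldol: soft enolization of the imide (not the ester) gives only Z-enolate 8, which adds to 3 through a chair Zimmerman–Traxler transition state on the face away from the benzyl group and so sets both new stereocentres (3S,4R) at once; the syn adduct then lactonizes onto the methyl ester to give the trans γ-lactone.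

Step 5
Reactants: 11 lactone imide
Product: 13 (2R,3S)-2-{13-[(tert-butyldiphenylsilyl)oxy]tridecyl}-5-oxooxolane-3-carboxylic acid, via peroxy acid 12 (not isolated)
Conditions: LiOH·H2O (2 equiv), 30% H2O2 (4 equiv), THF/H2O (3:1), 0 °C; aq. Na2SO3; 1 M HCl to pH 2
Reagents that add atoms: hydrogen peroxide, OO (acts as LiOOH; one oxygen ends as the acid OH)
Why: Hydroperoxide cleavage of the imide: LiOOH attacks the exocyclic carbonyl selectively and releases the auxiliary, sulfite reduces the peracid, and the stereocentres are untouched (trans is also the thermodynamic arrangement).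

Step 6
Reactants: 13 silyl-protected trans paraconic acid
Product: 15 (2R,3S)-2-{13-[(tert-butyldiphenylsilyl)oxy]tridecyl}-5-oxooxolane-3,4-dicarboxylic acid (C4 epimers; used crude), via magnesium dicarboxylate 14 (not isolated)
Conditions: MeOMgOCO2Me (2 M in DMF, 30 equiv), 130 °C, 48 h; cold 1 M HCl, Et2O
Reagents that add atoms: methoxymagnesium methyl carbonate, CO[Mg]OC(=O)OC
Why: Stiles carboxylation: magnesium held between the neighbouring carboxylate and the lactone enolate drives carboxylation of the lactone α-CH2; the new centre is a labile malonate-type centre that is destroyed in the next step.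

Step 7
Reactants: 15 crude lactone diacid
Product: 17 (2R,3S)-2-{13-[(tert-butyldiphenylsilyl)oxy]tridecyl}-4-methylidene-5-oxooxolane-3-carboxylic acid, via Mannich base 16 (not isolated)
Conditions: 37% aq. HCHO, PhNHMe, NaOAc, AcOH, rt, 2 h
Reagents that add atoms: formaldehyde, C=O
Why: Decarboxylative Mannich methylenation: the malonic half-acid adds to the N-methyl-N-phenyliminium ion and the Mannich base loses CO2 and amine to give the exocyclic alkene in a buffered acidic medium that does not isomerize it.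

Step 8
Reactants: 17 silyl-protected α-methylene acid
Product: 18 (2R,3S)-2-(13-hydroxytridecyl)-4-methylidene-5-oxooxolane-3-carboxylic acid
Conditions: HF·pyridine, THF, 0 °C → rt
Reagents that add atoms: none
Why: Fluoride-mediated desilylation driven by the Si–F bond; the acidic medium leaves the base-sensitive α-methylene lactone alone.

Step 9
Reactants: 18 hydroxy α-methylene acid
Product: 20 (2R,3S)-2-[13-(acetyloxy)tridecyl]-4-methylidene-5-oxooxolane-3-carboxylic acid, via mixed anhydride 19 (not isolated)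
Conditions: Ac2O (4 equiv), Sc(OTf)3 (2 mol %), MeCN/CH2Cl2, 0 °C; then THF/H2O, rt
Reagents that add atoms: acetic anhydride, CC(=O)OC(C)=O
Why: Lewis acid catalysed O-acetylation of the primary alcohol without base, so the alkene cannot migrate into the ring; the carboxyl group that is acetylated to mixed anhydride 19 is hydrolysed back by the water quench.

## Compound list

1 | tetradecane-1,14-diol | OCCCCCCCCCCCCCCO | starting material
2 | 14-[(tert-butyldiphenylsilyl)oxy]tetradecan-1-ol | OCCCCCCCCCCCCCCO[Si](c1ccccc1)(c1ccccc1)C(C)(C)C | intermediate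
3 | 14-[(tert-butyldiphenylsilyl)oxy]tetradecanal | O=CCCCCCCCCCCCCCO[Si](c1ccccc1)(c1ccccc1)C(C)(C)C | intermediate
4 | (4S)-4-benzyl-1,3-oxazolidin-2-one | O=C1N[C@@H](Cc2ccccc2)CO1 | starting material
5 | methyl 4-chloro-4-oxobutanoate | COC(=O)CCC(Cl)=O | starting material
6 | lithium (4S)-4-benzyl-2-oxo-1,3-oxazolidin-3-ide, N-lithio 4 (not isolated) | [Li]N1C(=O)OC[C@@H]1Cc1ccccc1 | intermediate
7 | methyl 4-[(4S)-4-benzyl-2-oxo-1,3-oxazolidin-3-yl]-4-oxobutanoate | COC(=O)CCC(=O)N1C(=O)OC[C@@H]1Cc1ccccc1 | intermediate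
8 | methyl (3Z)-4-[(4S)-4-benzyl-2-oxo-1,3-oxazolidin-3-yl]-4-[(dibutylboranyl)oxy]but-3-enoate (not isolated) | COC(=O)C/C=C(\OB(CCCC)CCCC)N1C(=O)OC[C@@H]1Cc1ccccc1 | intermediate
9 | methyl (3S,4R)-3-[(4S)-4-benzyl-2-oxo-1,3-oxazolidine-3-carbonyl]-17-[(tert-butyldiphenylsilyl)oxy]-4-[(dibutylboranyl)oxy]heptadecanoate (not isolated) | COC(=O)C[C@H](C(=O)N1C(=O)OC[C@@H]1Cc1ccccc1)[C@H](OB(CCCC)CCCC)CCCCCCCCCCCCCO[Si](c1ccccc1)(c1ccccc1)C(C)(C)C | intermediate
10 | methyl (3S,4R)-3-[(4S)-4-benzyl-2-oxo-1,3-oxazolidine-3-carbonyl]-17-[(tert-butyldiphenylsilyl)oxy]-4-hydroxyheptadecanoate (not isolated) | COC(=O)C[C@H](C(=O)N1C(=O)OC[C@@H]1Cc1ccccc1)[C@H](O)CCCCCCCCCCCCCO[Si](c1ccccc1)(c1ccccc1)C(C)(C)C | intermediate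
11 | (4S)-4-benzyl-3-[(2R,3S)-2-{13-[(tert-butyldiphenylsilyl)oxy]tridecyl}-5-oxooxolane-3-carbonyl]-1,3-oxazolidin-2-one | C1C(=O)O[C@H](CCCCCCCCCCCCCO[Si](c2ccccc2)(c2ccccc2)C(C)(C)C)[C@H]1C(=O)N3C(=O)OC[C@@H]3Cc3ccccc3 | intermediate
12 | (2R,3S)-2-{13-[(tert-butyldiphenylsilyl)oxy]tridecyl}-5-oxooxolane-3-carboperoxoic acid (not isolated) | C1C(=O)O[C@H](CCCCCCCCCCCCCO[Si](c2ccccc2)(c2ccccc2)C(C)(C)C)[C@H]1C(=O)OO | intermediate
13 | (2R,3S)-2-{13-[(tert-butyldiphenylsilyl)oxy]tridecyl}-5-oxooxolane-3-carboxylic acid | C1C(=O)O[C@H](CCCCCCCCCCCCCO[Si](c2ccccc2)(c2ccccc2)C(C)(C)C)[C@H]1C(=O)O | intermediate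
14 | magnesium (2R,3S)-2-{13-[(tert-butyldiphenylsilyl)oxy]tridecyl}-5-oxooxolane-3,4-dicarboxylate, C4 not fixed (not isolated) | [Mg+2].[O-]C(=O)C1C(=O)O[C@H](CCCCCCCCCCCCCO[Si](c2ccccc2)(c2ccccc2)C(C)(C)C)[C@H]1C([O-])=O | intermediate
15 | (2R,3S)-2-{13-[(tert-butyldiphenylsilyl)oxy]tridecyl}-5-oxooxolane-3,4-dicarboxylic acid, C4 epimers | OC(=O)C1C(=O)O[C@H](CCCCCCCCCCCCCO[Si](c2ccccc2)(c2ccccc2)C(C)(C)C)[C@H]1C(=O)O | intermediate
16 | (2R,3S)-2-{13-[(tert-butyldiphenylsilyl)oxy]tridecyl}-4-{[methyl(phenyl)amino]methyl}-5-oxooxolane-3,4-dicarboxylic acid, C4 not fixed (not isolated) | CN(CC1(C(=O)O)C(=O)O[C@H](CCCCCCCCCCCCCO[Si](c2ccccc2)(c2ccccc2)C(C)(C)C)[C@H]1C(=O)O)c3ccccc3 | intermediate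
17 | (2R,3S)-2-{13-[(tert-butyldiphenylsilyl)oxy]tridecyl}-4-methylidene-5-oxooxolane-3-carboxylic acid | C=C1C(=O)O[C@H](CCCCCCCCCCCCCO[Si](c2ccccc2)(c2ccccc2)C(C)(C)C)[C@H]1C(=O)O | intermediate
18 | (2R,3S)-2-(13-hydroxytridecyl)-4-methylidene-5-oxooxolane-3-carboxylic acid | C=C1C(=O)O[C@H](CCCCCCCCCCCCCO)[C@H]1C(=O)O | intermediate
19 | acetic (2R,3S)-2-[13-(acetyloxy)tridecyl]-4-methylidene-5-oxooxolane-3-carboxylic anhydride (not isolated) | C=C1C(=O)O[C@H](CCCCCCCCCCCCCOC(C)=O)[C@H]1C(=O)OC(C)=O | intermediate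
20 | (2R,3S)-2-[13-(acetyloxy)tridecyl]-4-methylidene-5-oxooxolane-3-carboxylic acid | C=C1C(=O)O[C@H](CCCCCCCCCCCCCOC(C)=O)[C@H]1C(=O)O | target

## Summary

Total step count: 9.
Longest linear sequence: 8 steps (steps 1, 2, 4, 5, 6, 7, 8, 9 from diol 1); step 3 is the one-step side branch.

## Steps most likely to fail

**Step 4 (aldol and lactonization).** The risks are incomplete or unselective enolization next to the ester, modest diastereoselectivity, or retro-aldol during lactonization. The fallback sets out from 5 and 3 and comes back at 13. It makes the same bond through a titanium enolate of a thiazolidinethione imide. Commercial (4S)-4-benzyl-1,3-thiazolidine-2-thione (S=C1N[C@@H](Cc2ccccc2)CS1) is N-acylated with 5 (Et3N, CH2Cl2, 0 °C) to the N-succinyl thiazolidinethione F1. Enolization with TiCl4, iPr2NEt and N-methylpyrrolidin-2-one (CH2Cl2, 0 → −78 °C) and addition of 3 gives the same (3S,4R) syn adduct, the thiazolidinethione hydroxy ester F2. Catalytic TsOH·H2O closes it to the trans lactone thioimide F3. LiOH in THF/H2O at 0 °C then displaces the thiazolidinethione and gives acid 13.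

**Step 6 (carboxylation at 130 °C).** The risks are incomplete carboxylation, loss of CO2 on work-up and erosion of the silyl ether under long heating. The fallback sets out from 13 and comes back at 17, replacing both the carboxylation and the decarboxylative Mannich step. Acid 13 is doubly deprotonated with LiN(SiMe3)2 (2.2 equiv, THF, −78 °C) to the dilithium carboxylate lactone enolate F4. This is aminomethylated with dimethyl(methylidene)ammonium iodide to the 4-[(dimethylamino)methyl] acid F5. N-methylation with MeI gives the trimethylammonium iodide F6. NaHCO3 (aq)/EtOAc at rt then eliminates trimethylamine and gives 17 after acidification.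

**Step 9 (acetylation of the free hydroxy acid).** Compound 18 is a heat- and base-sensitive α-methylene acid. The risks are alkene migration into the ring and oligoester formation through the mixed anhydride. The fallback sets out from 15 and comes back at 20. It puts the acetate on before the alkene exists. Crude 15 is desilylated (HF·pyridine, THF) to the hydroxy diacid F7. This is acetylated (Ac2O, cat. Sc(OTf)3, then water) to the acetoxy diacid F8. The step 7 conditions (aq. HCHO, PhNHMe, NaOAc, AcOH, rt), which an acetate tolerates, then give 20 directly through the acetoxy Mannich base F9. The sensitive α-methylene acid is thus formed last and not handled further.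

## Further compounds

F1 | step 4 | methyl 4-[(4S)-4-benzyl-2-sulfanylidene-1,3-thiazolidin-3-yl]-4-oxobutanoate | COC(=O)CCC(=O)N1C(=S)SC[C@@H]1Cc1ccccc1
F2 | step 4 | methyl (3S,4R)-3-[(4S)-4-benzyl-2-sulfanylidene-1,3-thiazolidine-3-carbonyl]-17-[(tert-butyldiphenylsilyl)oxy]-4-hydroxyheptadecanoate | COC(=O)C[C@H](C(=O)N1C(=S)SC[C@@H]1Cc1ccccc1)[C@H](O)CCCCCCCCCCCCCO[Si](c1ccccc1)(c1ccccc1)C(C)(C)C
F3 | step 4 | (4S)-4-benzyl-3-[(2R,3S)-2-{13-[(tert-butyldiphenylsilyl)oxy]tridecyl}-5-oxooxolane-3-carbonyl]-1,3-thiazolidine-2-thione | C1C(=O)O[C@H](CCCCCCCCCCCCCO[Si](c2ccccc2)(c2ccccc2)C(C)(C)C)[C@H]1C(=O)N3C(=S)SC[C@@H]3Cc3ccccc3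
F4 | step 6 | dilithium (2R,3S)-2-{13-[(tert-butyldiphenylsilyl)oxy]tridecyl}-5-oxido-2,3-dihydrofuran-3-carboxylate | C1=C([O-])O[C@H](CCCCCCCCCCCCCO[Si](c2ccccc2)(c2ccccc2)C(C)(C)C)[C@H]1C(=O)[O-].[Li+].[Li+]
F5 | step 6 | (2R,3S)-2-{13-[(tert-butyldiphenylsilyl)oxy]tridecyl}-4-[(dimethylamino)methyl]-5-oxooxolane-3-carboxylic acid, C4 epimers | CN(C)CC1C(=O)O[C@H](CCCCCCCCCCCCCO[Si](c2ccccc2)(c2ccccc2)C(C)(C)C)[C@H]1C(=O)O
F6 | step 6 | 1-[(4S,5R)-5-{13-[(tert-butyldiphenylsilyl)oxy]tridecyl}-4-carboxy-2-oxooxolan-3-yl]-N,N,N-trimethylmethanaminium iodide | C[N+](C)(C)CC1C(=O)O[C@H](CCCCCCCCCCCCCO[Si](c2ccccc2)(c2ccccc2)C(C)(C)C)[C@H]1C(=O)O.[I-]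
F7 | step 9 | (2R,3S)-2-(13-hydroxytridecyl)-5-oxooxolane-3,4-dicarboxylic acid, C4 epimers | OC(=O)C1C(=O)O[C@H](CCCCCCCCCCCCCO)[C@H]1C(=O)O
F8 | step 9 | (2R,3S)-2-[13-(acetyloxy)tridecyl]-5-oxooxolane-3,4-dicarboxylic acid, C4 epimers | OC(=O)C1C(=O)O[C@H](CCCCCCCCCCCCCOC(C)=O)[C@H]1C(=O)O
F9 | step 9 | (2R,3S)-2-[13-(acetyloxy)tridecyl]-4-{[methyl(phenyl)amino]methyl}-5-oxooxolane-3,4-dicarboxylic acid | CN(CC1(C(=O)O)C(=O)O[C@H](CCCCCCCCCCCCCOC(C)=O)[C@H]1C(=O)O)c2ccccc2
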